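The readings were computed from invented constants, noise included.

Product in the flask, followed so far as the epsilon run, reads 23.6% of the starting material charged at 20.0 min, its highest reading. The ledger is kept in starting material, the limiting reagent, as fractions of its charge. The product entry leaves 76.4% of the charge in unread entries: starting material still unused, and whatever else has formed. The eta run, charged 1.50 times as heavily, tops lower, at 19.1% at 15.0 min. It then pays out 3.4 percentage points by 40.0 min. In these two runs the heavier charge gives product the smaller share. Between these two runs the highest reading falls as the charge to the power 0.522, and this power is the charge exponent, a reading from two tops.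

| setting | epsilon | eta | flask |
|---|---|---|---|
| starting material | 0.020 M | 0.030 M | 0.020 M |
| gas | 2 mM (held) | 2 mM (held) | 2.0 mM (held) |
| catalyst | 10 µM | 10 µM | 10 µM |
| remark | the very flask that is asked about, followed so far | run made earlier |  |
| time |  |  | 50 min |

| run | time / min | product / % |
|---|---|---|
| epsilon | 5.00 | 12.7 |
| epsilon | 6.00 | 14.7 |
| epsilon | 8.00 | 17.7 |
| epsilon | 12.0 | 21.9 |
| epsilon | 15.0 | 22.8 |
| epsilon | 20.0 | 23.6 |
| eta | 5.00 | 11.9 |
| eta | 8.00 | 14.8 |
| eta | 10.0 | 16.5 |
| eta | 15.0 | 19.1 |
| eta | 25.0 | 17.7 |
| eta | 40.0 | 15.7 |

(readings scatter by 0.5 percentage points)

- the best time, 50 min at the latest, for product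
- the amount of product, in percent of the starting material charged, at that time

- at the start none of the gas is in solution

The last step of the epsilon run is 0.8 points against a scatter of 0.5 points. The reckoning here puts the flask's top near 20.0 min, at about 23.6%. The forecast differs in time: it gives 24% at 25 min, and expects the top not much later than the eta run's, since “the net slope is small and shrinking while loss grows with product”.

The flask gives 23.2% at 20.1 min, so the forecast's time stands 4.90 min late.

    gas ⇌ reagent, rate k1*(csat - [reagent]) (kL = 1.68 /min)
    2 starting material → homo dimer (k = 3.07 /M/min)
    starting material + reagent + catalyst ⇌ product + catalyst, rate k3*[starting material]*[reagent]*[catalyst] forward; the back reaction follows from the equilibrium constant (K = 519 /M, k = 50000 /M²/s)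

At 20.1 min the flask's ledger holds 23.2% product, 22.4% starting material and 54.4% homo dimer, each rounded, with two starting material counted in every homo dimer. The charge exponent was read from this flask's own epsilon run, so carrying the eta top without scatter, 18.8%, over to 23.3% for this flask, beside the flask's 23.2%, is no check. The neighbouring flask holds 1.70 times the charge, all else as before. The exponent takes 23.2% down to 17.6% there, and that flask's best is 17.5%.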